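**Retrosynthetic overview**

1. The plan rests on the C9(=O)–C10(Cl)=C11 unit of the five-membered ring (prostanoid numbering, ring = C8–C12). C10 is the only chlorinated carbon and lies between the C9 carbonyl and the C11 methine, so it can be taken out as CCl2, leaving the four-membered ring C8–C9–C11–C12 as a 1-silyloxycyclobutene.
2. Late stage: an anti aldol joins C7–C8 (setting C7 and C8) between the C8 lithium enolate of the O12-PMB chlorocyclopentenone and methyl (Z)-7-oxohept-5-enoate, followed by O7 acetylation and PMB removal.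
3. The silyloxycyclobutene comes from an achiral 3-alkoxy-3-octenylcyclobutanone by deprotonation of one of its two enantiotopic CH2 groups; this is the event that makes C12 stereogenic.
4. The cyclobutanone comes from dichloroketene (2+2) addition to the 2-alkoxy-1-alkene obtained by methylenation of 4-methoxybenzyl (Z)-non-3-enoate, then dechlorination.
5. Ring order: the four-membered carbocycle is built first and is then enlarged by one carbon to the cyclopentenone, the only ring of the target.

Key step: step 7

Remarks: atom labels C1–C20 follow prostanoid numbering (C1 ester carbon, ring C8–C12, C20 terminal methyl). Lithium bis(1-phenylethyl)amide has to remove a proton from the pro-S methylene of 8, with the sense of induction set by the amine enantiomer.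

**Route**

Step 1
Reactants: 1 (Z)-non-3-en-1-ol
Product: 2 (Z)-non-3-enoic acid
Conditions: CrO3, H2SO4, acetone/H2O, 0 °C, short contact time
Reagents that add atoms: water, O (delivered through the chromic acid formed from chromium trioxide, O=[Cr](=O)=O)
Why: Jones oxidation takes the primary alcohol to the carboxylic acid, and at 0 °C with short contact the skipped (Z)-alkene should neither isomerise nor move into conjugation.

Step 2
Reactants: 2 (Z)-non-3-enoic acid; 3 4-methoxybenzyl alcohol
Product: 4 4-methoxybenzyl (Z)-non-3-enoate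
Conditions: DCC, DMAP (5 mol %), CH2Cl2, 0 °C
Reagents that add atoms: 4-methoxybenzyl alcohol (3), COc1ccc(CO)cc1
Why: Steglich esterification under nearly neutral conditions, with little DMAP and low temperature so that the β,γ-unsaturated acyl group is not drawn into conjugation.

Step 3
Reactants: 4 4-methoxybenzyl (Z)-non-3-enoate
Product: 5 1-{[(4Z)-deca-1,4-dien-2-yloxy]methyl}-4-methoxybenzene
Conditions: Cp2TiMe2 (2.5 equiv), toluene, 65 °C, dark; filtration through basic Al2O3 with Et3N
Reagents that add atoms: dimethyltitanocene Cp2TiMe2, C[Ti+2]C.c1cc[cH-]c1.c1cc[cH-]c1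
Why: Petasis methylenation; the titanium methylidene formed by loss of methane exchanges the ester C=O for C=CH2 through an oxatitanacyclobutane, and the reagent is not basic enough to touch the doubly activated C13 methylene.

Step 4
Reactants: 5 1-{[(4Z)-deca-1,4-dien-2-yloxy]methyl}-4-methoxybenzene; 6 trichloroacetyl chloride
Product: 7 rac-2,2-dichloro-3-(4-methoxybenzyloxy)-3-[(Z)-oct-2-en-1-yl]cyclobutan-1-one
Conditions: Zn–Cu couple, 6 added slowly, Et2O/DME, 0 °C to rt
Reagents that add atoms: trichloroacetyl chloride (6), ClC(Cl)(Cl)C(Cl)=O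
Why: Zinc reduction of 6 releases dichloroketene, which undergoes the known thermal (2+2) ketene cycloaddition with the electron-rich 1,1-disubstituted enol ether far faster than with the unactivated C14=C15 alkene, the ketene carbonyl carbon bonding to the terminal CH2 and the CCl2 carbon to the oxygen-bearing carbon, while DME ties up ZnCl2 so that the acid-labile enol ether survives; the quaternary carbon forms racemic, which is of no consequence because step 5 makes it prochiral again.

Step 5
Reactants: 7 rac-2,2-dichloro-3-(4-methoxybenzyloxy)-3-[(Z)-oct-2-en-1-yl]cyclobutan-1-one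
Product: 8 3-(4-methoxybenzyloxy)-3-[(Z)-oct-2-en-1-yl]cyclobutan-1-one
Conditions: Zn–Cu couple, NH4Cl, MeOH, rt
Reagents that add atoms: none
Why: Reductive dehalogenation of the α,α-dichloroketone by zinc under nearly neutral buffered conditions removes both chlorines without ionising the tertiary PMB ether and gives a cyclobutanone with a mirror plane through C9 and C12.

Step 6
Reactants: 8 3-(4-methoxybenzyloxy)-3-[(Z)-oct-2-en-1-yl]cyclobutan-1-one
Product: 10 (S)-3-(4-methoxybenzyloxy)-3-[(Z)-oct-2-en-1-yl]-1-(trimethylsilyloxy)cyclobut-1-ene, via lithium cyclobutenolate 9 (not isolated)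
Conditions: C2-symmetric bis(1-phenylethyl)amine (its enantiomer chosen for the (S)-silyl enol ether), n-BuLi, THF, −78 °C; Me3SiCl, then 8 added slowly, −100 °C; Et3N, pentane, cold aq NaHCO3; used crude
Reagents that add atoms: chlorotrimethylsilane, C[Si](C)(C)Cl
Why: Enantioselective deprotonation of a prochiral cyclobutanone by a C2-symmetric chiral lithium amide with in situ silyl chloride quench is known for 3-substituted cyclobutanones; the amide distinguishes the two enantiotopic CH2 groups and so makes C12 a stereocentre (S, by removal of a proton from the pro-S arm that becomes C11), and immediate O-silylation at −100 °C keeps enolate 9 from equilibrating or expelling the C12 alkoxide.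

Step 7
Reactants: 10 (S)-3-(4-methoxybenzyloxy)-3-[(Z)-oct-2-en-1-yl]-1-(trimethylsilyloxy)cyclobut-1-ene; 11 chloroform
Product: 13 (S)-2-chloro-4-(4-methoxybenzyloxy)-4-[(Z)-oct-2-en-1-yl]cyclopent-2-en-1-one, via dichlorocarbene adduct 12 (not isolated)
Conditions: CHCl3 (5 equiv), KOtBu (1.3 equiv, added in portions), pentane, −40 to 0 °C; pH 7 buffer
Reagents that add atoms: chloroform (11), ClC(Cl)Cl
Why: Proposed new method: dichlorocarbene, formed by α-elimination from CHCl3 and KOtBu, should add in a concerted (2+1) cheletropic step to the electron-rich C9=C11 enol ether bond of 10 to give the 5,5-dichloro-1-silyloxybicyclo[2.1.0]pentane 12, whose central C9–C11 bond then breaks in a disrotatory cyclopropyl-to-allyl opening as the endo chloride leaves (the ring bonds to C8 and C12 turn inward, as the five-membered ring requires), and the 2-chloro-1-silyloxyallyl cation gives its silyl group to chloride to leave the C9 ketone and the C10(Cl)=C11 alkene. The closest known reactions are the dichlorocarbene ring expansion of five- and six-membered cyclic trimethylsilyl enol ethers to 2-chlorocycloalk-2-enones and the spontaneous rearrangement of dihalocarbene adducts of cyclobutenes to 2,3-dihalocyclopentenes; their combination on a 3-alkoxy-1-silyloxycyclobutene is untested. The five-membered ring is formed by one-carbon ring enlargement, not by a ring-closing bond: C10 is bonded to C9 and C11 in the cycloaddition and the old C9–C11 bond is cleaved, with release of both cyclopropane and cyclobutane strain as the driving force. No stereocentre is formed; C12 is a spectator whose (S) configuration is carried over, and both faces of carbene attack converge on one product because C10 ends sp2. The step needs chemoselectivity for the enol ether over the C14=C15 alkene, which the much higher nucleophilicity of a silyloxy-substituted alkene towards the electrophilic carbene should secure with a small excess of carbene, and the site of insertion is fixed by the position of the enol ether set in step 6. Adding the base last and in portions to 10 in excess CHCl3 at low temperature keeps free alkoxide low, so that the Si–O bond and the C12 ether (β to the new carbonyl) are not attacked.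

Step 8
Reactants: 14 hex-5-ynoic acid
Product: 16 7-hydroxyhept-5-ynoic acid, via dilithium acetylide carboxylate 15 (not isolated)
Conditions: n-BuLi (2.1 equiv), THF, −78 to 0 °C; (CH2O)n, 0 °C to rt; aq HCl
Reagents that add atoms: paraformaldehyde (as formaldehyde), C=O
Why: Double deprotonation gives the carboxylate acetylide 15, whose acetylide carbon adds to formaldehyde released from paraformaldehyde (acetylide addition to an aldehyde), the carboxylate being inert to the nucleophile.

Step 9
Reactants: 16 7-hydroxyhept-5-ynoic acid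
Product: 17 methyl 7-hydroxyhept-5-ynoate
Conditions: MeOH, H2SO4 (cat.), rt
Reagents that add atoms: methanol, CO
Why: Fischer esterification in excess methanol; the propargylic alcohol is stable to dilute acid at room temperature.

Step 10
Reactants: 17 methyl 7-hydroxyhept-5-ynoate
Product: 18 methyl (Z)-7-hydroxyhept-5-enoate
Conditions: H2 (1 atm), Pd/CaCO3 poisoned with Pb(OAc)2, quinoline, EtOAc, rt
Reagents that add atoms: none
Why: Lindlar semi-hydrogenation delivers both hydrogens to one face of the alkyne on the poisoned palladium surface and so gives the (Z)-alkene without over-reduction.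

Step 11
Reactants: 18 methyl (Z)-7-hydroxyhept-5-enoate
Product: 19 methyl (Z)-7-oxohept-5-enoate
Conditions: Dess–Martin periodinane, NaHCO3, CH2Cl2, 0 °C; used at once
Reagents that add atoms: none
Why: Buffered Dess–Martin oxidation of the allylic alcohol is neutral and fast, which should preserve the isomerisation-prone (Z)-enal if it is used cold and immediately.

Step 12
Reactants: 13 (S)-2-chloro-4-(4-methoxybenzyloxy)-4-[(Z)-oct-2-en-1-yl]cyclopent-2-en-1-one; 19 methyl (Z)-7-oxohept-5-enoate
Product: 21 methyl (5Z,7S)-7-[(1R,5S)-3-chloro-5-(4-methoxybenzyloxy)-5-[(Z)-oct-2-en-1-yl]-2-oxocyclopent-3-en-1-yl]-7-hydroxyhept-5-enoate, via lithium dienolate 20 (not isolated)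
Conditions: LiN(iPr)2, THF, −78 °C; 19, −78 °C, 15 min; AcOH in THF at −78 °C
Reagents that add atoms: methyl (Z)-7-oxohept-5-enoate (19), COC(=O)CCC/C=C\C=O
Why: Kinetic deprotonation at C8, the only enolisable position, gives the cross-conjugated enolate 20, which cannot expel the C12 ether without forming a cyclopentadienone; the aldol addition runs through a Zimmerman–Traxler chair in which the ring enolate is necessarily E(O) and the aldehyde chain equatorial, which gives the anti (7S,8R) relationship, and the aldehyde approaches C8 on the ring face that carries the C12 oxygen, away from the bulkier C13 methylene chain, which sets C8 as R with the two carbon chains trans.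

Step 13
Reactants: 21 methyl (5Z,7S)-7-[(1R,5S)-3-chloro-5-(4-methoxybenzyloxy)-5-[(Z)-oct-2-en-1-yl]-2-oxocyclopent-3-en-1-yl]-7-hydroxyhept-5-enoate
Product: 22 methyl (5Z,7S)-7-acetoxy-7-[(1R,5S)-3-chloro-5-(4-methoxybenzyloxy)-5-[(Z)-oct-2-en-1-yl]-2-oxocyclopent-3-en-1-yl]hept-5-enoate
Conditions: Ac2O, pyridine, DMAP (cat.), CH2Cl2, 0 °C
Reagents that add atoms: acetic anhydride, CC(=O)OC(C)=O
Why: DMAP-catalysed acylation of the only free hydroxyl, kept cold and short so that the new β-acetoxy ketone does not lose acetate by E1cB to the cross-conjugated dienone; no stereocentre is touched.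

Step 14
Reactants: 22 methyl (5Z,7S)-7-acetoxy-7-[(1R,5S)-3-chloro-5-(4-methoxybenzyloxy)-5-[(Z)-oct-2-en-1-yl]-2-oxocyclopent-3-en-1-yl]hept-5-enoate
Product: 23 punaglandin 8
Conditions: DDQ, CH2Cl2/pH 7 phosphate buffer, 0 °C to rt
Reagents that add atoms: none
Why: Oxidative cleavage of the 4-methoxybenzyl ether by DDQ (hydride abstraction at the electron-rich benzylic carbon, then hydrolysis of the oxocarbenium ion) at buffered pH should free the tertiary C12 alcohol without touching the isolated (Z)-alkenes, the chloroenone or the C7 acetate.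

**Compound list**

1 | (Z)-non-3-en-1-ol | CCCCC/C=C\CCO | starting material
2 | (Z)-non-3-enoic acid | CCCCC/C=C\CC(=O)O | intermediate
3 | 4-methoxybenzyl alcohol | COc1ccc(CO)cc1 | starting material
4 | 4-methoxybenzyl (Z)-non-3-enoate | CCCCC/C=C\CC(=O)OCc1ccc(OC)cc1 | intermediate
5 | 1-{[(4Z)-deca-1,4-dien-2-yloxy]methyl}-4-methoxybenzene | CCCCC/C=C\CC(=C)OCc1ccc(OC)cc1 | intermediate
6 | trichloroacetyl chloride | ClC(Cl)(Cl)C(Cl)=O | starting material
7 | rac-2,2-dichloro-3-(4-methoxybenzyloxy)-3-[(Z)-oct-2-en-1-yl]cyclobutan-1-one | CCCCC/C=C\CC1(OCc2ccc(OC)cc2)CC(=O)C1(Cl)Cl | intermediate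
8 | 3-(4-methoxybenzyloxy)-3-[(Z)-oct-2-en-1-yl]cyclobutan-1-one (achiral) | CCCCC/C=C\CC1(OCc2ccc(OC)cc2)CC(=O)C1 | intermediate
9 | lithium (S)-3-(4-methoxybenzyloxy)-3-[(Z)-oct-2-en-1-yl]cyclobut-1-en-1-olate | CCCCC/C=C\C[C@@]1(OCc2ccc(OC)cc2)C=C([O-])C1.[Li+] | intermediate (not isolated)
10 | (S)-3-(4-methoxybenzyloxy)-3-[(Z)-oct-2-en-1-yl]-1-(trimethylsilyloxy)cyclobut-1-ene | CCCCC/C=C\C[C@@]1(OCc2ccc(OC)cc2)C=C(O[Si](C)(C)C)C1 | intermediate (key-step precursor)
11 | chloroform | ClC(Cl)Cl | starting material
12 | (3S)-5,5-dichloro-3-(4-methoxybenzyloxy)-3-[(Z)-oct-2-en-1-yl]-1-(trimethylsilyloxy)bicyclo[2.1.0]pentane (cis-fused, both faces) | CCCCC/C=C\C[C@@]1(OCc2ccc(OC)cc2)C2C(Cl)(Cl)C2(O[Si](C)(C)C)C1 | intermediate (not isolated)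
13 | (S)-2-chloro-4-(4-methoxybenzyloxy)-4-[(Z)-oct-2-en-1-yl]cyclopent-2-en-1-one | CCCCC/C=C\C[C@@]1(OCc2ccc(OC)cc2)C=C(Cl)C(=O)C1 | intermediate (key-step product)
14 | hex-5-ynoic acid | C#CCCCC(=O)O | starting material
15 | lithium 6-lithiohex-5-ynoate | [Li+].[Li+].[C-]#CCCCC(=O)[O-] | intermediate (not isolated)
16 | 7-hydroxyhept-5-ynoic acid | OCC#CCCCC(=O)O | intermediate
17 | methyl 7-hydroxyhept-5-ynoate | COC(=O)CCCC#CCO | intermediate
18 | methyl (Z)-7-hydroxyhept-5-enoate | COC(=O)CCC/C=C\CO | intermediate
19 | methyl (Z)-7-oxohept-5-enoate | COC(=O)CCC/C=C\C=O | intermediate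
20 | lithium (S)-2-chloro-4-(4-methoxybenzyloxy)-4-[(Z)-oct-2-en-1-yl]cyclopenta-1,5-dien-1-olate (C8=C9 enolate) | CCCCC/C=C\C[C@@]1(OCc2ccc(OC)cc2)C=C(Cl)C([O-])=C1.[Li+] | intermediate (not isolated)
21 | methyl (5Z,7S)-7-[(1R,5S)-3-chloro-5-(4-methoxybenzyloxy)-5-[(Z)-oct-2-en-1-yl]-2-oxocyclopent-3-en-1-yl]-7-hydroxyhept-5-enoate | CCCCC/C=C\C[C@@]1(OCc2ccc(OC)cc2)C=C(Cl)C(=O)[C@@H]1[C@H](/C=C\CCCC(=O)OC)O | intermediate
22 | methyl (5Z,7S)-7-acetoxy-7-[(1R,5S)-3-chloro-5-(4-methoxybenzyloxy)-5-[(Z)-oct-2-en-1-yl]-2-oxocyclopent-3-en-1-yl]hept-5-enoate | CCCCC/C=C\C[C@@]1(OCc2ccc(OC)cc2)C=C(Cl)C(=O)[C@@H]1[C@H](/C=C\CCCC(=O)OC)OC(C)=O | intermediate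
23 | punaglandin 8, methyl (5Z,7S)-7-acetoxy-7-[(1R,5S)-3-chloro-5-hydroxy-5-[(Z)-oct-2-en-1-yl]-2-oxocyclopent-3-en-1-yl]hept-5-enoate (7S,8R,12S) | CCCCC/C=C\C[C@@]1(O)C=C(Cl)C(=O)[C@@H]1[C@H](/C=C\CCCC(=O)OC)OC(C)=O | target

**Step count**

Total steps: 14. Longest linear sequence: 10 (steps 1–7, then 12–14); the aldehyde branch is steps 8–11.

**Steps most likely to fail**

1. Step 7 (the untested ring enlargement). What may go wrong: alkoxide removes the silyl group before the carbene arrives, which returns achiral 8 or lets the potassium enolate expel the C12 ether. The carbene may also add to the C14=C15 alkene, or the base may degrade the chloroenone once formed. Fallback with known chemistry, setting out from 10 and coming back at 13: MeLi in THF at −78 °C cleaves the Si–O bond of 10 to enolate 9, which is trapped with PhNTf2 as (S)-3-(4-methoxybenzyloxy)-3-[(Z)-oct-2-en-1-yl]cyclobut-1-en-1-yl trifluoromethanesulfonate F1. Reduction with Pd(OAc)2/PPh3, HCO2H and Bu3N in DMF gives (R)-3-(4-methoxybenzyloxy)-3-[(Z)-oct-2-en-1-yl]cyclobut-1-ene F2. Dichlorocarbene (CHCl3, KOtBu; the base is now harmless) adds to the strained ring alkene, and the adduct rearranges spontaneously, as is known for cyclobutenes. This should give (3S)-1,5-dichloro-3-(4-methoxybenzyloxy)-3-[(Z)-oct-2-en-1-yl]cyclopent-1-ene F3, with chloride returning to C9, the allyl terminus remote from the quaternary C12. AgNO3 in aqueous acetone converts the allylic chloride to (4S)-2-chloro-4-(4-methoxybenzyloxy)-4-[(Z)-oct-2-en-1-yl]cyclopent-2-en-1-ol F4, and Dess–Martin oxidation gives 13.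

2. Step 6. What may go wrong: the chiral amide discriminates poorly between the two enantiotopic CH2 groups, because the two C12 substituents differ little in size, or the C12 alkoxide is lost by E1cB from the lithium enolate before silylation. Fallback, setting out from 8 and coming back at 13: soft enolisation with Me3SiOTf and Et3N in CH2Cl2 at 0 °C, which forms no free enolate, gives racemic 3-(4-methoxybenzyloxy)-3-[(Z)-oct-2-en-1-yl]-1-(trimethylsilyloxy)cyclobut-1-ene F5. The conditions of step 7 then give, through the racemic dichlorocarbene adduct F6, racemic 2-chloro-4-(4-methoxybenzyloxy)-4-[(Z)-oct-2-en-1-yl]cyclopent-2-en-1-one F7. Preparative HPLC on a cellulose carbamate chiral stationary phase separates 13 from its (R)-enantiomer F8, which is set aside; the absolute configuration is assigned at this stage.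

3. Step 12. What may go wrong: the enolate or the amine isomerises the (Z)-enal to the (E)-enal, retro-aldol equilibration erodes the anti relationship, or the aldehyde attacks the wrong face of C8. Fallback, setting out from 17 and 13 and coming back at 22: the alkyne is kept as a masked (Z)-alkene. Dess–Martin oxidation of 17 gives methyl 7-oxohept-5-ynoate F9, which cannot isomerise. Enolate 20 (from 13 and LiN(iPr)2, −78 °C) adds to it to give methyl (7R)-7-[(1R,5S)-3-chloro-5-(4-methoxybenzyloxy)-5-[(Z)-oct-2-en-1-yl]-2-oxocyclopent-3-en-1-yl]-7-hydroxyhept-5-ynoate F10 (same spatial arrangement as 21; the descriptor changes with the alkyne). Ac2O/pyridine gives the propargylic acetate methyl (7R)-7-acetoxy-7-[(1R,5S)-3-chloro-5-(4-methoxybenzyloxy)-5-[(Z)-oct-2-en-1-yl]-2-oxocyclopent-3-en-1-yl]hept-5-ynoate F11. Semi-hydrogenation over Pd/CaCO3 poisoned with Pb(OAc)2 and quinoline then gives 22.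

**Further compounds**

F1 | step 7 | (S)-3-(4-methoxybenzyloxy)-3-[(Z)-oct-2-en-1-yl]cyclobut-1-en-1-yl trifluoromethanesulfonate | CCCCC/C=C\C[C@@]1(OCc2ccc(OC)cc2)C=C(OS(=O)(=O)C(F)(F)F)C1
F2 | step 7 | (R)-3-(4-methoxybenzyloxy)-3-[(Z)-oct-2-en-1-yl]cyclobut-1-ene | CCCCC/C=C\C[C@@]1(OCc2ccc(OC)cc2)C=CC1
F3 | step 7 | (3S)-1,5-dichloro-3-(4-methoxybenzyloxy)-3-[(Z)-oct-2-en-1-yl]cyclopent-1-ene | CCCCC/C=C\C[C@@]1(OCc2ccc(OC)cc2)C=C(Cl)C(Cl)C1
F4 | step 7 | (4S)-2-chloro-4-(4-methoxybenzyloxy)-4-[(Z)-oct-2-en-1-yl]cyclopent-2-en-1-ol | CCCCC/C=C\C[C@@]1(OCc2ccc(OC)cc2)C=C(Cl)C(O)C1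
F5 | step 6 | rac-3-(4-methoxybenzyloxy)-3-[(Z)-oct-2-en-1-yl]-1-(trimethylsilyloxy)cyclobut-1-ene | CCCCC/C=C\CC1(OCc2ccc(OC)cc2)C=C(O[Si](C)(C)C)C1
F6 | step 6 | rac-5,5-dichloro-3-(4-methoxybenzyloxy)-3-[(Z)-oct-2-en-1-yl]-1-(trimethylsilyloxy)bicyclo[2.1.0]pentane | CCCCC/C=C\CC1(OCc2ccc(OC)cc2)C2C(Cl)(Cl)C2(O[Si](C)(C)C)C1
F7 | step 6 | rac-2-chloro-4-(4-methoxybenzyloxy)-4-[(Z)-oct-2-en-1-yl]cyclopent-2-en-1-one | CCCCC/C=C\CC1(OCc2ccc(OC)cc2)C=C(Cl)C(=O)C1
F8 | step 6 | (R)-2-chloro-4-(4-methoxybenzyloxy)-4-[(Z)-oct-2-en-1-yl]cyclopent-2-en-1-one | CCCCC/C=C\C[C@]1(OCc2ccc(OC)cc2)C=C(Cl)C(=O)C1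
F9 | step 12 | methyl 7-oxohept-5-ynoate | COC(=O)CCCC#CC=O
F10 | step 12 | methyl (7R)-7-[(1R,5S)-3-chloro-5-(4-methoxybenzyloxy)-5-[(Z)-oct-2-en-1-yl]-2-oxocyclopent-3-en-1-yl]-7-hydroxyhept-5-ynoate | CCCCC/C=C\C[C@@]1(OCc2ccc(OC)cc2)C=C(Cl)C(=O)[C@@H]1[C@H](C#CCCCC(=O)OC)O
F11 | step 12 | methyl (7R)-7-acetoxy-7-[(1R,5S)-3-chloro-5-(4-methoxybenzyloxy)-5-[(Z)-oct-2-en-1-yl]-2-oxocyclopent-3-en-1-yl]hept-5-ynoate | CCCCC/C=C\C[C@@]1(OCc2ccc(OC)cc2)C=C(Cl)C(=O)[C@@H]1[C@H](C#CCCCC(=O)OC)OC(C)=O
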